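The plan rests on cutting both aryl bonds of the pyran ring, C4–C4a and O1–C8a, which sit on adjacent benzene carbons. An aryne spanning C4a/C8a is trapped by 3-methylbut-2-enal: formal [2+2] addition of the C=O group gives a benzoxete, which opens to an ortho-quinone methide and closes by oxa-6π electrocyclisation, so the whole 2,2-dimethyl-2H-pyran ring forms in one operation. The feature exploited is that O1 and C4 are attached to neighbouring benzene carbons, with C5 next to C4a: a bromine at C5 polarises the aryne so that oxygen lands on C8a, and later becomes an indolyl group. The precursor is an ortho-silylaryl triflate made from 2-bromoisovanillin.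

Key step: step 5

Remark: chromene numbering (O1, C2, C3, C4, C4a, C5 to C8, C8a) is used for the target positions throughout; compounds 1, 9 and 15 and all reagents are assumed to be commercial; the target has no stereocentre.

Step 1
Reactants: 1 2-bromo-3-hydroxy-4-methoxybenzaldehyde (2-bromoisovanillin)
Product: 2 2-bromo-4-methoxy-3-(methoxymethoxy)benzaldehyde
Conditions: MOMCl, iPr2NEt, CH2Cl2, 0 °C to rt
Reagents that add atoms: chloromethyl methyl ether (MOMCl), COCCl
Why: O-alkylation of the phenol (MOM ether formation) with a small, very reactive electrophile should proceed despite the flanking Br and OMe groups, and the acetal is stable to all basic, organometallic and fluoride steps that follow.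

Step 2
Reactants: 2 2-bromo-4-methoxy-3-(methoxymethoxy)benzaldehyde
Product: 4 2-bromo-4-methoxy-3-(methoxymethoxy)phenol, via aryl formate 3 (not isolated)
Conditions: mCPBA, CH2Cl2, rt; then K2CO3 (cat.), MeOH, rt
Reagents that add atoms: meta-chloroperoxybenzoic acid (mCPBA), O=C(OO)c1cccc(Cl)c1
Why: Baeyer–Villiger (Dakin-type) oxidation, in which the electron-rich para-methoxyaryl group migrates to give the formate, followed by methanolysis, should replace the formyl group by OH at the future C4a.

Step 3
Reactants: 4 2-bromo-4-methoxy-3-(methoxymethoxy)phenol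
Product: 5 2-bromo-6-iodo-4-methoxy-3-(methoxymethoxy)phenol
Conditions: NIS, MeCN, 0 °C to rt
Reagents that add atoms: N-iodosuccinimide, O=C1CCC(=O)N1I
Why: Electrophilic aromatic iodination should go ortho to the free OH (para to the OMOM group, future C8a), since the para position is blocked and the only other free position is meta to OH.

Step 4
Reactants: 5 2-bromo-6-iodo-4-methoxy-3-(methoxymethoxy)phenol
Product: 8 2-bromo-4-methoxy-3-(methoxymethoxy)-6-(trimethylsilyl)phenyl trifluoromethanesulfonate, via aryl trimethylsilyl ether 6 (not isolated), via lithium 2-silylphenoxide 7 (not isolated)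
Conditions: HMDS, THF, 70 °C, then evaporate; n-BuLi (1.05 equiv), THF, −78 °C; Tf2O, −78 °C to rt
Reagents that add atoms: hexamethyldisilazane, C[Si](C)(C)N[Si](C)(C)C; trifluoromethanesulfonic anhydride, O=S(=O)(OS(=O)(=O)C(F)(F)F)C(F)(F)F
Why: O-silylation, iodine–lithium exchange (much faster than exchange at the bromide), 1,3-retro-Brook O-to-C silyl migration and O-triflation of the resulting phenoxide form the standard one-pot route to ortho-silylaryl triflates.

Step 5
Reactants: 8 2-bromo-4-methoxy-3-(methoxymethoxy)-6-(trimethylsilyl)phenyl trifluoromethanesulfonate; 9 3-methylbut-2-enal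
Product: 13 5-bromo-7-methoxy-6-(methoxymethoxy)-2,2-dimethyl-2H-chromene, via aryne 10 (not isolated), via benzoxete 11 (not isolated), via ortho-quinone methide 12 (not isolated)
Conditions: CsF (3 equiv), 9 (5 equiv), MeCN, rt to 50 °C
Reagents that add atoms: none
Why: Fluoride removes the silyl group of 8 and triflate leaves to give aryne 10; the carbonyl oxygen of 9 adds to the aryne carbon remote from bromine (the future C8a) and the aryl anion, now next to bromine at the future C4a, collapses onto the oxocarbenium carbon, a formal [2+2] addition that gives benzoxete 11. Thermal 4π ring opening of 11 gives ortho-quinone methide 12, whose oxa-6π electrocyclisation forms O1–C2 and restores the benzene ring. The closest known reaction type is the annulation of arynes from ortho-silylaryl triflates by α,β-unsaturated aldehydes to 2H-chromenes, related to aryne insertion into the C=O bond of formamides. The four-membered ring closes by 4-exo collapse of the zwitterion and the pyran ring by thermal disrotatory 6π electrocyclisation; no stereocentre survives, since the benzoxete carbon becomes sp2 and either alkene geometry of 12 funnels to 13 through reversible reclosure to 11. The step needs oxygen at C8a and carbon at C4a: bromine at C5 distorts and polarises the aryne as in 3-haloarynes so that nucleophiles attack the distal carbon, and the unsubstituted C8–H side offers no steric opposition. Attack at C=O instead of the C=C bond or an ene reaction at the methyl groups relies on the nucleophilic carbonyl oxygen of the electron-poor enal, used in excess.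

Step 6
Reactants: 13 5-bromo-7-methoxy-6-(methoxymethoxy)-2,2-dimethyl-2H-chromene
Product: 14 5,8-dibromo-7-methoxy-6-(methoxymethoxy)-2,2-dimethyl-2H-chromene
Conditions: NBS (1.05 equiv), MeCN, −20 to 0 °C, dark
Reagents that add atoms: N-bromosuccinimide, O=C1CCC(=O)N1Br
Why: Electrophilic aromatic bromination with NBS in dry MeCN should take the only free ring position, C8, which is ortho to both O1 and the methoxy group, while the absence of water and light disfavours attack on the C3=C4 bond.

Step 7
Reactants: 14 5,8-dibromo-7-methoxy-6-(methoxymethoxy)-2,2-dimethyl-2H-chromene; 15 tert-butyl 3-(4,4,5,5-tetramethyl-1,3,2-dioxaborolan-2-yl)indole-1-carboxylate (3 equiv)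
Product: 16 di-tert-butyl 3,3'-[7-methoxy-6-(methoxymethoxy)-2,2-dimethyl-2H-chromene-5,8-diyl]bis(indole-1-carboxylate)
Conditions: Pd(OAc)2 (10 mol%), SPhos (20 mol%), K3PO4, toluene/H2O (10:1), 90 °C
Reagents that add atoms: none
Why: A double Suzuki–Miyaura coupling with a dialkylbiarylphosphine ligand should engage both di-ortho-substituted aryl bromides, the excess of N-Boc-protected boronate offsetting protodeboronation.

Step 8
Reactants: 16 di-tert-butyl 3,3'-[7-methoxy-6-(methoxymethoxy)-2,2-dimethyl-2H-chromene-5,8-diyl]bis(indole-1-carboxylate)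
Product: 17 kumbicin C, 5,8-di(1H-indol-3-yl)-7-methoxy-2,2-dimethyl-2H-chromen-6-ol
Conditions: HCl (4 M in dioxane), MeOH, 50 °C
Reagents that add atoms: none
Why: Acid-catalysed acetal exchange with methanol should remove the MOM ether and acidolysis should remove both indole N-Boc carbamates (loss of 2-methylpropene and CO2) under conditions that a 2,2-dimethyl-2H-chromene tolerates.

Compound list
1 | 2-bromo-3-hydroxy-4-methoxybenzaldehyde | COc1ccc(C=O)c(Br)c1O | starting material
2 | 2-bromo-4-methoxy-3-(methoxymethoxy)benzaldehyde | COCOc1c(OC)ccc(C=O)c1Br | intermediate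
3 | 2-bromo-4-methoxy-3-(methoxymethoxy)phenyl formate | COCOc1c(OC)ccc(OC=O)c1Br | intermediate
4 | 2-bromo-4-methoxy-3-(methoxymethoxy)phenol | COCOc1c(OC)ccc(O)c1Br | intermediate
5 | 2-bromo-6-iodo-4-methoxy-3-(methoxymethoxy)phenol | COCOc1c(OC)cc(I)c(O)c1Br | intermediate
6 | [2-bromo-6-iodo-4-methoxy-3-(methoxymethoxy)phenoxy]trimethylsilane | COCOc1c(OC)cc(I)c(O[Si](C)(C)C)c1Br | intermediate
7 | lithium 2-bromo-4-methoxy-3-(methoxymethoxy)-6-(trimethylsilyl)phenoxide | COCOc1c(OC)cc([Si](C)(C)C)c([O-])c1Br.[Li+] | intermediate
8 | 2-bromo-4-methoxy-3-(methoxymethoxy)-6-(trimethylsilyl)phenyl trifluoromethanesulfonate | COCOc1c(OC)cc([Si](C)(C)C)c(OS(=O)(=O)C(F)(F)F)c1Br | intermediate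
9 | 3-methylbut-2-enal | CC(C)=CC=O | starting material
10 | 3-bromo-5-methoxy-4-(methoxymethoxy)benzyne (1,2-didehydrobenzene) | COCOC1=C(Br)C#CC=C1OC | intermediate
11 | 3-bromo-5-methoxy-4-(methoxymethoxy)-2-(2-methylprop-1-enyl)-2H-benzoxete (racemic) | COCOc1c(OC)cc2OC(C=C(C)C)c2c1Br | intermediate
12 | 5-bromo-3-methoxy-4-(methoxymethoxy)-6-(3-methylbut-2-enylidene)cyclohexa-2,4-dien-1-one | COCOC1=C(Br)C(=CC=C(C)C)C(=O)C=C1OC | intermediate
13 | 5-bromo-7-methoxy-6-(methoxymethoxy)-2,2-dimethyl-2H-chromene | COCOc1c(OC)cc2OC(C)(C)C=Cc2c1Br | intermediate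
14 | 5,8-dibromo-7-methoxy-6-(methoxymethoxy)-2,2-dimethyl-2H-chromene | COCOc1c(OC)c(Br)c2OC(C)(C)C=Cc2c1Br | intermediate
15 | tert-butyl 3-(4,4,5,5-tetramethyl-1,3,2-dioxaborolan-2-yl)indole-1-carboxylate | CC(C)(C)OC(=O)n1cc(B2OC(C)(C)C(C)(C)O2)c2ccccc12 | starting material
16 | di-tert-butyl 3,3'-[7-methoxy-6-(methoxymethoxy)-2,2-dimethyl-2H-chromene-5,8-diyl]bis(indole-1-carboxylate) | COCOc1c(OC)c(-c2cn(C(=O)OC(C)(C)C)c3ccccc23)c2OC(C)(C)C=Cc2c1-c1cn(C(=O)OC(C)(C)C)c2ccccc12 | intermediate
17 | kumbicin C | COc1c(O)c(-c2c[nH]c3ccccc23)c2c(c1-c1c[nH]c3ccccc13)OC(C)(C)C=C2 | target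

Total step count: 8. Longest linear sequence: 8 steps, from 1 to 17.

Steps most likely to fail

Step 5. The aryne may be consumed by an ene reaction with the allylic methyl groups of the enal, or the enal may self-condense under fluoride, so that capture at the C=O group is inefficient. The fallback sets out from 8 and builds the same ring stepwise. The aryne is generated with CsF in DMF as solvent and trap; C=O insertion of the formamide and aqueous work-up should give 6-bromo-2-hydroxy-4-methoxy-5-(methoxymethoxy)benzaldehyde F1, with the same orientation control by bromine. Addition of 2-methylprop-1-enylmagnesium bromide (2.2 equiv, THF, 0 °C) should give 3-bromo-2-(1-hydroxy-3-methylbut-2-en-1-yl)-5-methoxy-4-(methoxymethoxy)phenol F2 (racemic). Mild cyclodehydration (PPTS cat., toluene, 60 °C) passes through ortho-quinone methide 12 and comes back to the route at 13.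

Step 6. Bromine transfer to the electron-rich C3=C4 bond may compete with ring substitution at C8. The fallback sets out from 8 and halogenates before the alkene exists. Salicylaldehyde F1 is made as above and brominated with NBS (MeCN, 0 °C) at its only free ring position, ortho to the phenol, to give 3,6-dibromo-2-hydroxy-4-methoxy-5-(methoxymethoxy)benzaldehyde F3. Addition of 2-methylprop-1-enylmagnesium bromide gives 3,6-dibromo-2-(1-hydroxy-3-methylbut-2-en-1-yl)-5-methoxy-4-(methoxymethoxy)phenol F4 (racemic). Cyclodehydration (PPTS cat., toluene, 60 °C) comes back to the route at 14.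

Step 7. Protodeboronation of the indol-3-yl boronate may outrun transmetalation at the two hindered C–Br bonds, stopping at mono-coupling. The fallback sets out from 14 and replaces the boron nucleophile by an organozinc (Negishi coupling). Commercial tert-butyl 3-iodoindole-1-carboxylate is converted with iPrMgCl·LiCl (THF, −40 °C) and then ZnCl2 into [1-(tert-butoxycarbonyl)indol-3-yl]zinc chloride F5. Coupling of F5 (3 equiv) with 14 under Pd(OAc)2/SPhos in THF at 60 °C comes back to the route at 16.

Further compounds
F1 | step 5 | 6-bromo-2-hydroxy-4-methoxy-5-(methoxymethoxy)benzaldehyde | COCOc1c(OC)cc(O)c(C=O)c1Br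
F2 | step 5 | 3-bromo-2-(1-hydroxy-3-methylbut-2-en-1-yl)-5-methoxy-4-(methoxymethoxy)phenol (racemic) | COCOc1c(OC)cc(O)c(C(O)C=C(C)C)c1Br
F3 | step 6 | 3,6-dibromo-2-hydroxy-4-methoxy-5-(methoxymethoxy)benzaldehyde | COCOc1c(OC)c(Br)c(O)c(C=O)c1Br
F4 | step 6 | 3,6-dibromo-2-(1-hydroxy-3-methylbut-2-en-1-yl)-5-methoxy-4-(methoxymethoxy)phenol (racemic) | COCOc1c(OC)c(Br)c(O)c(C(O)C=C(C)C)c1Br
F5 | step 7 | [1-(tert-butoxycarbonyl)indol-3-yl]zinc chloride | CC(C)(C)OC(=O)n1cc([Zn]Cl)c2ccccc12
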